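**Plan**

- Retrosynthesis: the prenyl group is removed from C6 (aryl–allyl bond, through the 6-bromide) and the C3 carbinol is traced back to the C3 ketone. The cuts that follow are C4–C4a of the pyran ring, the tertiary ether bond O1–C2, and last the CH2–CH2 link between rings A and B.
- Enabling feature: C4a of ring A sits ortho to O1 and para to the C7 oxygen, the most electron-rich carbon available to an oxidised enol ether–arene pair, so the pyranone can be closed there at an anode.
- Forward: rings A and B are joined as a dihydrostilbene (Wittig, hydrogenation); one ring-A phenol is masked as its MOM ether and the other is etherified with the tertiary bromo ketone.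
- The pyran ring, the only ring made, closes in step 8; C3 reduction, C6 bromination, prenyl coupling and deprotection finish the target.
- Stereochemistry: the single stereocentre, C3 (R), comes from catalyst-controlled CBS reduction of the chroman-3-one with the (S)-oxazaborolidine; no later step touches it.

Key step: step 8

Remark: the alkene of step 3 is expected as an E/Z mixture and is carried on as such, since both isomers give the same dihydrostilbene in step 4; ring-A locants follow chroman numbering (O1, C2, C3, C4, C4a, C5–C8, C8a).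

**Route**

Step 1
Reactants: 1 3,4-dihydroxybenzaldehyde
Product: 2 3,4-bis(pivaloyloxy)benzaldehyde
Conditions: PivCl (2.3 equiv), Et3N, DMAP (cat.), CH2Cl2, 0 °C to rt
Reagents that add atoms: pivaloyl chloride, CC(C)(C)C(Cl)=O
Why: DMAP-catalysed O-acylation of both catechol hydroxyls should be clean, and the hindered, electron-withdrawing pivalates are chosen to resist the later bases and to switch ring B off towards oxidation and bromination.

Step 2
Reactants: 3 3,5-bis(benzyloxy)benzyl bromide
Product: 4 [3,5-bis(benzyloxy)benzyl]triphenylphosphonium bromide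
Conditions: PPh3, toluene, reflux
Reagents that add atoms: triphenylphosphine, c1ccc(cc1)P(c1ccccc1)c1ccccc1
Why: SN2 quaternisation of triphenylphosphine by a primary benzylic bromide is a standard phosphonium salt formation and the salt should crystallise from toluene.

Step 3
Reactants: 4 [3,5-bis(benzyloxy)benzyl]triphenylphosphonium bromide; 2 3,4-bis(pivaloyloxy)benzaldehyde
Product: 6 1,3-bis(benzyloxy)-5-[2-(3,4-bis(pivaloyloxy)phenyl)ethenyl]benzene (E/Z mixture), via phosphonium ylide 5 (not isolated)
Conditions: NaN(SiMe3)2 (0.95 equiv), THF, 0 °C; then 2, −78 °C to rt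
Reagents that add atoms: none
Why: Wittig olefination of the aryl aldehyde by the pre-formed semi-stabilised benzylic ylide should be faster than any attack on the hindered aryl pivalates, the slight deficit of non-nucleophilic amide base leaves no free base, and the alkene geometry is irrelevant.

Step 4
Reactants: 6 1,3-bis(benzyloxy)-5-[2-(3,4-bis(pivaloyloxy)phenyl)ethenyl]benzene
Product: 7 5-[2-(3,4-bis(pivaloyloxy)phenyl)ethyl]benzene-1,3-diol
Conditions: H2 (1 atm), 10% Pd/C, EtOAc/EtOH, rt
Reagents that add atoms: none
Why: heterogeneous catalytic hydrogenation should saturate the stilbene double bond and hydrogenolyse both benzyl ethers in one operation, while aryl pivalates are inert to these conditions.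

Step 5
Reactants: 7 5-[2-(3,4-bis(pivaloyloxy)phenyl)ethyl]benzene-1,3-diol
Product: 8 3-[2-(3,4-bis(pivaloyloxy)phenyl)ethyl]-5-(methoxymethoxy)phenol
Conditions: MOMCl (1.0 equiv), i-Pr2NEt, CH2Cl2, 0 °C to rt; recovered 7 and bis-ether recycled
Reagents that add atoms: chloromethyl methyl ether, COCCl
Why: Williamson-type acetalisation of one of two equivalent phenols with one equivalent of MOMCl under a weak amine base is a routine statistical mono-protection, and it avoids a free phenoxide that could attack the pivalates.

Step 6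
Reactants: 8 3-[2-(3,4-bis(pivaloyloxy)phenyl)ethyl]-5-(methoxymethoxy)phenol; 9 3-bromo-3-methylbutan-2-one
Product: 10 3-{3-[2-(3,4-bis(pivaloyloxy)phenyl)ethyl]-5-(methoxymethoxy)phenoxy}-3-methylbutan-2-one
Conditions: 9 (3 equiv), K2CO3, DMF, 50 °C
Reagents that add atoms: none
Why: Williamson O-alkylation of a phenoxide by a tertiary α-bromo carbonyl compound is activated by the adjacent carbonyl group, as in the preparation of aryloxyisobutyrates, and the excess of 9 should make up for loss by elimination.

Step 7
Reactants: 10 3-{3-[2-(3,4-bis(pivaloyloxy)phenyl)ethyl]-5-(methoxymethoxy)phenoxy}-3-methylbutan-2-one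
Product: 11 tert-butyl{[3-{3-[2-(3,4-bis(pivaloyloxy)phenyl)ethyl]-5-(methoxymethoxy)phenoxy}-3-methylbut-1-en-2-yl]oxy}dimethylsilane (TBS enol ether of 10)
Conditions: TBSOTf, Et3N, CH2Cl2, 0 °C
Reagents that add atoms: tert-butyldimethylsilyl trifluoromethanesulfonate, CC(C)(C)[Si](C)(C)OS(=O)(=O)C(F)(F)F
Why: soft enolisation with a silyl triflate and a tertiary amine (enol silylation) can only engage the methyl group, the other α-carbon being quaternary, so a single terminal silyl enol ether should form while the amine excess protects the MOM acetal.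

Step 8
Reactants: 11 TBS enol ether of 10
Product: 12 5-[2-(3,4-bis(pivaloyloxy)phenyl)ethyl]-7-(methoxymethoxy)-2,2-dimethylchroman-3-one
Conditions: RVC anode, Pt cathode, undivided cell, constant current (8 mA, ca. 2.1 F/mol), 0.1 M LiClO4, MeOH/CH2Cl2 (1:4), 2,6-lutidine, rt
Reagents that add atoms: none
Why: Anodic removal of one electron from the silyl enol ether–dialkoxyarene pair (similar oxidation potentials, either radical cation leading to the same bond) is followed by bonding of the terminal enol carbon C4 to the ortho carbon C4a; a second electron transfer, loss of the aryl proton to 2,6-lutidine and transfer of the silyl group to methanol restore the arene and release the C3 ketone. The closest known reaction type is the intramolecular anodic coupling of enol ethers and silyl enol ethers with alkoxyarenes and furans, an oxidative Friedel–Crafts-type annulation. The pyran ring closes in a 6-endo-trig mode with respect to the enol ether, both C3 and C4 becoming ring members, and the gem-dimethyl group at C2 holds the chain in the folded conformation (Thorpe–Ingold effect). No stereocentre is created. The step needs site selectivity for C4a over the other ortho carbon (later C8) and chemoselectivity for ring A over ring B: C4a is para to the MOM-bearing oxygen whereas the other site lies between the two oxygens, the position that 5-alkylresorcinol diethers use least in electrophilic substitution, and ring B is pushed beyond the working potential by its two pivalates. Ketone 10 can enolise towards its methyl group only, so 11 is a single enol ether, and passing only about 2 F/mol at constant current should limit further oxidation of 12.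

Step 9
Reactants: 12 5-[2-(3,4-bis(pivaloyloxy)phenyl)ethyl]-7-(methoxymethoxy)-2,2-dimethylchroman-3-one
Product: 13 (3R)-5-[2-(3,4-bis(pivaloyloxy)phenyl)ethyl]-7-(methoxymethoxy)-2,2-dimethylchroman-3-ol
Conditions: (S)-2-methyl-CBS-oxazaborolidine (0.2 equiv), BH3·SMe2, THF, −20 °C; MeOH quench
Reagents that add atoms: none
Why: in this Corey–Bakshi–Shibata reduction the (S)-oxazaborolidine should bind the carbonyl oxygen anti to the quaternary C2 (large group, C4H2 being the small one) and deliver hydride to the face that gives the 3R alcohol, in the same sense as (R)-1-phenylethanol from acetophenone, and aryl pivalates are not reduced by borane at this temperature.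

Step 10
Reactants: 13 (3R)-5-[2-(3,4-bis(pivaloyloxy)phenyl)ethyl]-7-(methoxymethoxy)-2,2-dimethylchroman-3-ol
Product: 14 (3R)-6-bromo-5-[2-(3,4-bis(pivaloyloxy)phenyl)ethyl]-7-(methoxymethoxy)-2,2-dimethylchroman-3-ol
Conditions: NBS (1.05 equiv), MeCN, −20 to 0 °C, dark
Reagents that add atoms: N-bromosuccinimide, O=C1CCC(=O)N1Br
Why: electrophilic aromatic bromination with NBS in acetonitrile should go to C6, para to O1 and ortho to the MOM ether, because 5-alkylresorcinol diethers brominate next to the alkyl group and not between the two oxygens (C8), and the acyloxy-substituted ring B is far less reactive.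

Step 11
Reactants: 14 (3R)-6-bromo-5-[2-(3,4-bis(pivaloyloxy)phenyl)ethyl]-7-(methoxymethoxy)-2,2-dimethylchroman-3-ol; 15 prenylboronic acid pinacol ester
Product: 16 (3R)-5-[2-(3,4-bis(pivaloyloxy)phenyl)ethyl]-7-(methoxymethoxy)-2,2-dimethyl-6-(3-methylbut-2-en-1-yl)chroman-3-ol
Conditions: 15 (2 equiv), Pd(OAc)2 (5 mol%), 2-di-tert-butylphosphino-2',4',6'-triisopropylbiphenyl (10 mol%), K3PO4 (aq.), MeCN, 70 °C, degassed
Reagents that add atoms: none
Why: in this Suzuki–Miyaura coupling of an allylboronate the bulky di-tert-butyl biarylphosphine should let the allylpalladium intermediate equilibrate to the primary σ-allyl form, and the doubly ortho-substituted aryl group further disfavours reductive elimination at the tertiary terminus, so the linear prenyl arene is expected.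

Step 12
Reactants: 16 (3R)-5-[2-(3,4-bis(pivaloyloxy)phenyl)ethyl]-7-(methoxymethoxy)-2,2-dimethyl-6-(3-methylbut-2-en-1-yl)chroman-3-ol
Product: 17 (3R)-5-[2-(3,4-bis(pivaloyloxy)phenyl)ethyl]-2,2-dimethyl-6-(3-methylbut-2-en-1-yl)chromane-3,7-diol
Conditions: HCl (0.5 M in MeOH, cat.), MeOH, 0 °C to rt, stopped at full conversion
Reagents that add atoms: none
Why: acid-catalysed acetal exchange with methanol cleaves phenolic MOM ethers under conditions mild enough to leave aryl pivalates intact and, at room temperature and short contact time, should not add the new phenol across the neighbouring prenyl double bond.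

Step 13
Reactants: 17 (3R)-5-[2-(3,4-bis(pivaloyloxy)phenyl)ethyl]-2,2-dimethyl-6-(3-methylbut-2-en-1-yl)chromane-3,7-diol
Product: 18 (3R)-5-[2-(3,4-dihydroxyphenyl)ethyl]-2,2-dimethyl-6-(3-methylbut-2-en-1-yl)chromane-3,7-diol (CNP0369548.1)
Conditions: K2CO3 (excess), degassed MeOH, Ar, rt; then dilute aqueous acid to pH 4
Reagents that add atoms: none
Why: base-mediated transesterification with methanol removes both aryl pivalates as methyl pivalate, exclusion of oxygen protects the catecholate until acidification, and neither the prenyl group nor the C3 stereocentre is affected.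

**Compound list**

1 | 3,4-dihydroxybenzaldehyde | O=Cc1ccc(O)c(O)c1 | starting material
2 | 3,4-bis(pivaloyloxy)benzaldehyde | O=Cc1ccc(OC(=O)C(C)(C)C)c(OC(=O)C(C)(C)C)c1 | intermediate
3 | 3,5-bis(benzyloxy)benzyl bromide | BrCc1cc(OCc2ccccc2)cc(OCc2ccccc2)c1 | starting material
4 | [3,5-bis(benzyloxy)benzyl]triphenylphosphonium bromide | [Br-].c1ccc(cc1)[P+](Cc1cc(OCc2ccccc2)cc(OCc2ccccc2)c1)(c1ccccc1)c1ccccc1 | intermediate
5 | [3,5-bis(benzyloxy)benzylidene]triphenylphosphorane (phosphonium ylide) | c1ccc(cc1)P(=Cc1cc(OCc2ccccc2)cc(OCc2ccccc2)c1)(c1ccccc1)c1ccccc1 | intermediate (not isolated)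
6 | 1,3-bis(benzyloxy)-5-[2-(3,4-bis(pivaloyloxy)phenyl)ethenyl]benzene, E/Z mixture (geometry left open) | C(=Cc1ccc(OC(=O)C(C)(C)C)c(OC(=O)C(C)(C)C)c1)c1cc(OCc2ccccc2)cc(OCc2ccccc2)c1 | intermediate
7 | 5-[2-(3,4-bis(pivaloyloxy)phenyl)ethyl]benzene-1,3-diol | Oc1cc(O)cc(CCc2ccc(OC(=O)C(C)(C)C)c(OC(=O)C(C)(C)C)c2)c1 | intermediate
8 | 3-[2-(3,4-bis(pivaloyloxy)phenyl)ethyl]-5-(methoxymethoxy)phenol | COCOc1cc(O)cc(CCc2ccc(OC(=O)C(C)(C)C)c(OC(=O)C(C)(C)C)c2)c1 | intermediate
9 | 3-bromo-3-methylbutan-2-one | CC(=O)C(C)(C)Br | starting material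
10 | 3-{3-[2-(3,4-bis(pivaloyloxy)phenyl)ethyl]-5-(methoxymethoxy)phenoxy}-3-methylbutan-2-one | CC(=O)C(C)(C)Oc1cc(OCOC)cc(CCc2ccc(OC(=O)C(C)(C)C)c(OC(=O)C(C)(C)C)c2)c1 | intermediate
11 | tert-butyl{[3-{3-[2-(3,4-bis(pivaloyloxy)phenyl)ethyl]-5-(methoxymethoxy)phenoxy}-3-methylbut-1-en-2-yl]oxy}dimethylsilane | C=C(O[Si](C)(C)C(C)(C)C)C(C)(C)Oc1cc(OCOC)cc(CCc2ccc(OC(=O)C(C)(C)C)c(OC(=O)C(C)(C)C)c2)c1 | intermediate
12 | 5-[2-(3,4-bis(pivaloyloxy)phenyl)ethyl]-7-(methoxymethoxy)-2,2-dimethylchroman-3-one | CC1(C)Oc2cc(OCOC)cc(CCc3ccc(OC(=O)C(C)(C)C)c(OC(=O)C(C)(C)C)c3)c2CC1=O | intermediate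
13 | (3R)-5-[2-(3,4-bis(pivaloyloxy)phenyl)ethyl]-7-(methoxymethoxy)-2,2-dimethylchroman-3-ol | COCOc1cc2c(c(CCc3ccc(OC(=O)C(C)(C)C)c(OC(=O)C(C)(C)C)c3)c1)C[C@@H](O)C(C)(C)O2 | intermediate
14 | (3R)-6-bromo-5-[2-(3,4-bis(pivaloyloxy)phenyl)ethyl]-7-(methoxymethoxy)-2,2-dimethylchroman-3-ol | COCOc1cc2c(c(CCc3ccc(OC(=O)C(C)(C)C)c(OC(=O)C(C)(C)C)c3)c1Br)C[C@@H](O)C(C)(C)O2 | intermediate
15 | prenylboronic acid pinacol ester | CC(C)=CCB1OC(C)(C)C(C)(C)O1 | starting material
16 | (3R)-5-[2-(3,4-bis(pivaloyloxy)phenyl)ethyl]-7-(methoxymethoxy)-2,2-dimethyl-6-(3-methylbut-2-en-1-yl)chroman-3-ol | COCOc1cc2c(c(CCc3ccc(OC(=O)C(C)(C)C)c(OC(=O)C(C)(C)C)c3)c1CC=C(C)C)C[C@@H](O)C(C)(C)O2 | intermediate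
17 | (3R)-5-[2-(3,4-bis(pivaloyloxy)phenyl)ethyl]-2,2-dimethyl-6-(3-methylbut-2-en-1-yl)chromane-3,7-diol | Oc1cc2c(c(CCc3ccc(OC(=O)C(C)(C)C)c(OC(=O)C(C)(C)C)c3)c1CC=C(C)C)C[C@@H](O)C(C)(C)O2 | intermediate
18 | (3R)-5-[2-(3,4-dihydroxyphenyl)ethyl]-2,2-dimethyl-6-(3-methylbut-2-en-1-yl)chromane-3,7-diol (CNP0369548.1) | CC(C)=CCc1c(O)cc2c(c1CCc1ccc(O)c(O)c1)C[C@@H](O)C(C)(C)O2 | target

**Step count**

Total: 13 steps. Longest linear sequence: 12 steps (3 → 4 → 6 → 7 → 8 → 10 → 11 → 12 → 13 → 14 → 16 → 17 → 18; the branch from 1 through 2 is equally long).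

**Steps most likely to fail, with fallbacks**

1. Step 8, the anodic ring closure. The product still carries an oxidisable dialkoxyarene and an enolisable ketone, so it may be consumed by further oxidation, or methanol may capture the radical cation before the ring closes, and mass balance would be lost. The fallback forms the same C4–C4a bond without an oxidant. Setting out from ketone 10, the lithium enolate (LiN(SiMe3)2, THF, −78 °C) would be acylated with 2,2,2-trifluoroethyl trifluoroacetate to the trifluoroacetyl diketone F1, which is not isolated. Detrifluoroacetylative (Regitz-type) diazo transfer with methanesulfonyl azide, Et3N and one equivalent of water in MeCN would give the diazo ketone F2. Its decomposition with Rh2(OAc)4 (cat.) in CH2Cl2 at rt should lead, by attack of the rhodium carbenoid on the ortho aryl carbon (formal aromatic C–H insertion, the established way from aryloxy diazo ketones to chroman-3-ones), to chromanone 12, where the route is rejoined. The site preference for the carbon para to the MOM ether is the same.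

2. Step 11, the prenyl coupling. Transmetalation through the γ-carbon followed by fast reductive elimination would give the 1,1-dimethylallyl isomer, and oxidative addition of zerovalent palladium to the electron-rich, doubly ortho-substituted bromide may be slow enough for protodeboronation of 15 to win. In the fallback, bromide 14 would undergo Stille coupling with allyltributylstannane (Pd(PPh3)4, LiCl, DMF, 90 °C), where no regiochemical question arises, to give the 6-allyl chromanol F3. Olefin cross-metathesis with an excess of 2-methyl-2-butene (second-generation Grubbs catalyst, (H2IMes)(PCy3)Cl2Ru=CHPh, CH2Cl2, 40 °C) would then turn the allyl into the prenyl group and return to 16.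

3. Step 6, the tertiary ether formation. Dehydrobromination of 9 to 3-methylbut-3-en-2-one and conjugate addition of the phenoxide would give the isomeric primary ether, and long exposure of the phenoxide invites acyl transfer from ring B. In the fallback, phenol 8 would be O-alkylated with 3-chloro-3-methylbut-1-yne under copper catalysis (CuCl2·2H2O cat., DBU, MeCN, 0 °C), a reliable way to tertiary propargyl aryl ethers, giving the 1,1-dimethylpropargyl aryl ether F4. Markovnikov hydration of its terminal alkyne (Hg(OTf)2 cat., H2O, MeCN, rt) would deliver methyl ketone 10, where the route continues.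

**Further compounds**

F1 | step 8 | 1,1,1-trifluoro-5-{3-[2-(3,4-bis(pivaloyloxy)phenyl)ethyl]-5-(methoxymethoxy)phenoxy}-5-methylhexane-2,4-dione (trifluoroacetyl diketone, not isolated) | O=C(CC(=O)C(F)(F)F)C(C)(C)Oc1cc(OCOC)cc(CCc2ccc(OC(=O)C(C)(C)C)c(OC(=O)C(C)(C)C)c2)c1
F2 | step 8 | 1-diazo-3-{3-[2-(3,4-bis(pivaloyloxy)phenyl)ethyl]-5-(methoxymethoxy)phenoxy}-3-methylbutan-2-one | [N-]=[N+]=CC(=O)C(C)(C)Oc1cc(OCOC)cc(CCc2ccc(OC(=O)C(C)(C)C)c(OC(=O)C(C)(C)C)c2)c1
F3 | step 11 | (3R)-6-allyl-5-[2-(3,4-bis(pivaloyloxy)phenyl)ethyl]-7-(methoxymethoxy)-2,2-dimethylchroman-3-ol | COCOc1cc2c(c(CCc3ccc(OC(=O)C(C)(C)C)c(OC(=O)C(C)(C)C)c3)c1CC=C)C[C@@H](O)C(C)(C)O2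
F4 | step 6 | 1-[2-(3,4-bis(pivaloyloxy)phenyl)ethyl]-3-(methoxymethoxy)-5-[(2-methylbut-3-yn-2-yl)oxy]benzene | C#CC(C)(C)Oc1cc(OCOC)cc(CCc2ccc(OC(=O)C(C)(C)C)c(OC(=O)C(C)(C)C)c2)c1
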